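Wednesday's flask got 1.53 times Thursday's initiator, but after 120 min it held 1.22 times the monomer in chains. Take the logarithm of both ratios and divide, and you get 0.477. Call this n, the initiator exponent: the slope of log monomer in chains against log initiator, at equal times with the other charges equal. It is a reading, and each point in it scatters by 1 percentage point.

| setting | Thursday's | Wednesday's | flask |
|---|---|---|---|
| free monomer | 0.49 M (fed, over 2.0 h) | 0.49 M (fed, over 2.0 h) | 0.49 M (fed, over 2.0 h) |
| protic impurity | 0.49 M | 0.49 M | 0.490 M |
| initiator | 1.7 mM | 2.6 mM | 1.2 mM |
| remark | run made earlier; the fed solution adds 0.10 times the starting volume | run made earlier; the fed solution adds 0.10 times the starting volume | the fed solution adds 0.10 times the starting volume |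
| time |  |  | 3.0 h |

- Thursday's (time / min: monomer in chains / %, free monomer / %): 15.0: 0, 11.1; 40.0: 5.7, 28.8; 80.0: 15.4, 45.1; 120: 29.4, 60.8
- Wednesday's (time / min: monomer in chains / %, free monomer / %): 8.00: 0, 5.8; 20.0: 0, 15.2; 50.0: 4.6, 31.6; 120: 36.0, 54.6

(standard deviation of a reading: 1 percentage point)

- every charge counts on the volume at the start, and the solution that is fed holds the whole dose
- the average divides the monomer in chains by the number of chains, living and dead together; two radicals that join make one chain
- the earlier runs do not show the number of chains; that part of a forecast is a guess
- percentages count the whole charge, also what has not yet gone in

- average number of monomer units in a chain (living and dead chains, two that joined counted as one) at 3.0 h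
- part of the free monomer that has reacted at 3.0 h

Two chemists argue over the new flask, which gets 1.2 mM of initiator. The forecaster counts “about one chain per initiator”. With about 0.22 M of monomer in chains, her forecast is an average of 180, between 40 and 600. It has 61 % of the free monomer reacted, between 55 % and 67 %.

A colleague reads n instead. It lies near 0.5, not 1, and he reads that as radicals that start slowly and end in pairs, at a steady level (a steady state). Chains, in his view, count the initiator already broken, not the initiator charged. The runs do not show that amount, so he gives no figure, but he puts the average above 180. He does commit to two things. First, n carries Thursday's 29.4 % down to 24.9 % for this flask after the same 120 min. Second, if chains follow the initiator, the average at equal times with the other charges equal goes as initiator to the power n − 1.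

The flask gives an average of 756, with 61.0 % reacted.

    protic impurity + free monomer → quenched substrate (k = 0.350 /M/h)
    free monomer + initiating radical → growing radical + monomer in chains (k = 3.60 × 10⁵ /M/s)
    free monomer + growing radical → monomer in chains + growing radical, rate k3*[growing radical]*[free monomer] (k = 3.50 × 10⁷ /M/h)
    2 growing radical → dead chain (k = 2.30 × 10⁸ /M/s)
    initiator → 2 initiating radical (k = 0.0890 /h)

At 3.00 h this flask held 2.56 × 10⁻⁴ M of dead chain, which over the volume after the feed is about a quarter of the initiator charged. The forecaster's count comes nearer late: left to 30.0 h, this flask keeps 6.93 % of its initiator and averages 323, against 291 by her count. For monomer in chains in this flask at 2.00 h, n gave 24.9 % and the flask held 26.4 %. For the neighbour flask with 3.0 × 10⁻⁴ M of initiator, n turns 756 into 1560, and that flask gives 1770.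

The runs were computed for substances that don't exist; scatter was added.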